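The earlier runs and the new flask are calculated for substances that don't exist; noise was put on by code.

The south-east flask could not take its E into solution: of the 2.7 M charged, G rose to about 1.09 M and stayed there, with solid E still beside it.

all flasks: E 2.7 M; Q 2.16 M

| charge | remark | time |
|---|---|---|
| south-east | the very flask that is asked about, followed so far |  |
| flask |  | 3.0 h |

south-east run (percent of the E charged)

| time / min | D / % | G / % | E / % |
|---|---|---|---|
| 3.00 | 0.7 | 25.2 | 71.6 |
| 10.0 | 0.9 | 38.5 | 54.4 |
| 15.0 | 0.4 | 40.6 | 51.7 |
| 25.0 | 0 | 40.5 | 48.0 |
| 40.0 | 1.9 | 40.3 | 42.8 |

(scatter of a reading: 0.5 percentage points)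

- solid, in amounts per volume of the solution: E, Q
- at the start none of E is in solution
- at the start none of Q is in solution
- G is what E becomes in solution
- G means what is dissolved; the solid is not counted in it

- how much D there is at 3.0 h, in percent of the E charged
- concentration of G in solution at 3.0 h, in percent of saturation

I read the table column by column. In the G column the last rows, 40.6 %, 40.5 % and 40.3 %, agree within the scatter: a steady state, which I took for saturation. The first row set against that level gave 2.15 min, the time in which dissolving closes half the gap. In the E column, the rows at 15.0 min and 40.0 min gave 91.7 min as the solid half-life, the time in which solid E falls to half at that pace. That first-order fall was my guess. From the last row to 3.0 h lie 1.53 solid half-lives, so my estimate was 14.9 % of E. Dissolving is much faster than the solid's fall, so I let G trail its ceiling by E times the ratio of the two half-lives, 0.35 percentage points, on the assumption that the solid's loss passes through solution. That made 99.1 % of saturation. The D column stayed too near the scatter for a figure of my own.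

The forecast gave 15 % (5 % to 35 %) and 96 % (78 % to 100 %), with “Solid E therefore runs out near 170 min”, whereas my count kept solid in the flask at 3.0 h.

The flask gave 13.3 % of D and 98.5 % of saturation, with E at 7.83 %.

    E ⇌ G, rate k1*(cs1 - [G]) while solid is left; crystals form when [G] > cs1 (solubility = 1.10 M, k = 0.338 min⁻¹)
    G + L → D (k = 0.00963 M⁻¹ min⁻¹)
    G + D → Z (k = 0.00410 M⁻¹ min⁻¹)
    D ⇌ J (K = 0.150, k = 0.0405 min⁻¹)
    Q ⇌ L, rate k5*(cs5 - [L]) while solid is left; crystals form when [L] > cs5 (solubility = 0.840 M, k = 0.00927 min⁻¹)
    2 E → X (k = 0.00242 M⁻¹ min⁻¹)

That E means 2.45 halvings after the last row, against my 1.53, so the flask's solid fell faster late on than the half-life said. A reading of the same flask at 2.0 h takes the same count: 0.872 solid half-lives after the last row, for an estimate of 23.4 % of E and G at 98.6 % of saturation. At that reading E stood at 21.0 %, G at 40.2 % of the charge, and D at 8.31 %.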